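Before adding coupling partner or cutting precatalyst, I reckon what each move can do to the rate at 20% conversion.

| setting | elm | cedar | flask |
|---|---|---|---|
| substrate | 0.013 M | 0.030 M | 0.020 M |
| coupling partner | 0.80 equiv | 0.80 equiv | 0.800 equiv |
| precatalyst | 0.36 mol% | 0.36 mol% | 0.36 mol% |
| remark | run made earlier | run made earlier |  |

- elm (time / h: target / %): 3.00: 0; 5.00: 0; 10.0: 0; 20.0: 3; 40.0: 9
- cedar (time / h: target / %): 8.00: 0; 15.0: 3; 20.0: 9; 30.0: 10; 40.0: 20

(readings scatter by 2 percentage points)

- factor on the rate of making target when 20% of the substrate are converted if coupling partner is charged twice over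
- factor on the rate when 20% of the substrate are converted if precatalyst is charged at 0.08 mol% instead



Elm reads 0% at 10.0 h and 9% at 40.0 h, and cedar reads 20% at 40.0 h, so target appears late. Both runs charge 0.80 equiv and 0.36 mol%, so they don't part the coupling partner from the substrate.

First setting: the coupling partner, charged at 0.800 equiv, is the limiting reagent. I work with what is left. At 20% conversion the flask keeps 75.0% of its charge, and a doubled charge keeps 87.5% of twice as much. So at the same conversion of substrate, c(coupling partner) stands higher by a factor of 2.33, the partner lever. The apparent order is ln(rate factor)/ln(lever); I take it to lie between 0 and 1, which puts the rate factor between 1 and the lever.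

Second setting: 0.08 mol% of precatalyst is 0.222 of the flask's loading. The lag suggests that catalyst appears with time, and I expect the leaner loading to reach 20% later, with a smaller share of its precatalyst left. So I expect a factor above 0.222.

The forecast gives 1.6 for the doubled charge and 0.22 for the leaner loading, and says of the first: “That gives a factor from 1 to 2.33, so I take about 1.6.” My reckoning parts from it on the second, where I expect more than 0.222.

The flask gives 1.10 for the doubled charge, below the forecast, and 0.369 for the leaner loading, above it.

    substrate + free catalyst ⇌ catalyst intermediate A (K = 300 M⁻¹, k = 0.110 M⁻¹ s⁻¹)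
    coupling partner + catalyst intermediate A ⇌ catalyst intermediate B (K = 600 M⁻¹, k = 0.520 M⁻¹ s⁻¹)
    catalyst intermediate B → free catalyst + target (k = 0.00590 s⁻¹)
    precatalyst → free catalyst (k = 3.50 × 10⁻⁶ s⁻¹)

At 1.64 d, catalyst intermediate A in the flask has a half-life of 0.028 h by its forward step to catalyst intermediate B alone. The lever of 2.33 returns 1.10, an apparent partner order of 0.109. The same rule on the leaner loading, with 0.222 in the lever's place, gives an apparent precatalyst order of 0.663.

(The runs were computed with constants of no real substance.)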